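## Analysis of the target

Tamadone (12) is a flavone: a 4H-chromen-4-one in which benzo ring A is fused to pyranone ring C, and C2 of ring C carries phenyl ring B. Ring A has no hydrogen left; it bears a free hydroxyl at C5 and methoxy groups at C6, C7 and C8, while ring B is a resorcinol unit with free hydroxyls at C2' and C4'. The molecule has no stereocentre, so every problem is one of regiochemistry and chemoselectivity. The sensitive functions are three phenols on two electron-rich, easily oxidized rings and three methyl ethers that must stay while the oxygen at C5 alone is set free; the 5-hydroxyl is hydrogen bonded to the C4 carbonyl, and the same peri relationship makes an ether at C5 the first one a chelating Lewis acid removes. The difficulty lies in the four contiguous oxygens of ring A, only one of which is unmasked, and in the ortho oxygen at C2', which crowds the C2–C1' junction and burdens the classical condensations with a doubly oxygenated benzoyl or benzaldehyde partner. The strategy rests on the C2–C1' bond itself. C2 is the β-carbon of the vinylogous ester of ring C and carries an electron-poor C–H bond in a chromone lacking ring B, whereas C1' is ortho to O2' and para to O4', the most nucleophilic carbon of a resorcinol diether; since ring A has no C–H bond, such a chromone offers a metal only C2–H and C3–H.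

## Retrosynthetic reasoning

**12 ⇒ 11.** Three O–alkyl bonds are cut: the two O–isopropyl bonds on ring B and the O–methyl bond at C5. Flavone 11 is the 2',4'-di-O-isopropyl, 5-O-methyl ether of 12. This leaves every phenol masked until the last step, so no free phenol has to pass through an oxidative metal-catalysed step. The forward reaction is a Lewis-acid dealkylation with a boron trihalide. It must remove the secondary ethers and the carbonyl-chelated 5-methyl ether and leave the methoxy groups at C6, C7 and C8. Isopropyl is chosen because methyl ethers on ring B could not be told apart from those on ring A, and benzyl ethers would add aromatic and benzylic C–H bonds to the coupling step.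

**11 ⇒ 8 + 10.** The C2–C1' bond is cut, giving chromone 8 (rings A and C complete) and diether 10 (ring B). This is the only C–C bond that joins two intact aromatic units. Cutting inside ring C instead would need a 2,4-dioxygenated acyl or formyl partner and extra condensation and redox steps. The gain is convergence without prefunctionalization: both partners react through C–H bonds, and 10 is symmetric, so its C4 and C6 are the same site. The forward reaction is a dehydrogenative coupling under divalent palladium catalysis with a silver carboxylate as terminal oxidant. It must choose C2 over C3 on 8, choose C4 over C2 and C5 on 10, and favour cross- over homo-coupling.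

**8 ⇒ 5 + 6 (through 7).** The O1–C2 and C2–C3 bonds of the pyranone are cut. C2 is a one-carbon unit at the formic acid oxidation level, supplied by amide acetal 6. Acetophenone 5 provides C3, C4 and the phenol oxygen. The forward sequence condenses the acetyl methyl group of 5 with 6 to enaminone 7 and closes the ring under acid with loss of the amine. This route gives a chromone unsubstituted at both C2 and C3, which is what the coupling needs.

**5 ⇒ 4.** The aryl–acetyl bond is cut. Phenol 4 has a single unsubstituted ring carbon, and it lies ortho to the hydroxyl, so a Friedel–Crafts acetylation can give only 5.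

**4 ⇒ 2 (through 3) ⇒ 1.** The phenolic C–O bond is traced back to an aryl–formyl bond by a Baeyer–Villiger oxidation through formate 3, and the formyl group of aldehyde 2 to a C–H bond of tetramethoxybenzene 1. Compound 1 is symmetric with two equivalent free positions, so formylation has one outcome. Formylation then oxygen insertion is the reliable way to put a fifth oxygen on a ring that direct oxidants would take to a quinone.

**10 ⇒ 9.** The two O–isopropyl bonds are cut; resorcinol 9 is alkylated twice in a Williamson etherification.

## Alternatives that were turned down

**Alternative 1:** Ring A is dismantled instead of the C2–C1' bond. The C4a–C5 bond is cut, and C5 to C8 with their oxygens are traced to a four-membered ring. The precursor is A2, a 2,3,4-trimethoxycyclobutenone carrying a 6-aryl-4-pyranon-2-yl group at C4. In the forward key step, thermolysis of A2 should open the cyclobutenone to a dienylketene. Its ketene carbon closes onto the free pyranone carbon next to the point of attachment, and tautomerization aromatizes ring A to give A1, the bis(benzyl) ether of 12.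
- *For:* the oxygen at C5 comes from the ketene carbonyl and is born as a free hydroxyl, while the other three oxygens are methyl ethers from the start. The chosen route differentiates ring A only in its last step, so on this point Alternative 1 is stronger.
- *Against:* the electrocyclization must engage a C=C bond of an electron-poor, cross-conjugated pyranone, not an electron-rich arene. A2 also needs a 2-aryl-4-pyranone metalated next to the ring oxygen in the presence of its own carbonyl, 1,2-addition to a squaric diester, and O-methylation of a hindered tertiary alkoxide. All of this is linear chemistry on material that already contains ring B, and the benzyl ethers must still be removed.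
- *Comparison:* the chosen strategy builds ring A by plain aromatic chemistry on symmetric 1 with no regiochemical choice. Its one uncertain step joins two cheap fragments, and it is several steps shorter.

**Alternative 2:** Ring B is built de novo by cutting C1'–C2' and C5'–C6'. The chromone carries an ethynyl group at C2 (A4), and the other four ring carbons with both oxygens come from diene A5, 1-methoxy-1,3-bis(trimethylsilyloxy)buta-1,3-diene. In the forward key step, heating A4 with A5 should give a [4+2] adduct. Acidic work-up then expels the methoxy group and the silyl groups and aromatizes ring B to A3, the 5-O-methyl ether of 12.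
- *For:* the nucleophilic CH2 terminus of A5 matches the alkyne terminus, which is the vinylogous acceptor position of the C4 carbonyl, so the oxygens should land at C2' and C4' with no site-selectivity question. Ring B arrives as free phenols, and only the peri demethylation remains. On certainty of ring-B regiochemistry and on protecting-group economy it is as strong as or stronger than the chosen route.
- *Against:* the alkyne is activated only through the chromone π-system, so the cycloaddition would need heat that the acid- and heat-labile diene A5 tolerates poorly. Open-chain conjugate addition without ring closure is a likely diversion. A4 also has to be made from a chromone such as 8 by functionalizing C2 and then alkynylating, which adds steps.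
- *Comparison:* both routes hang ring B on the same chromone core. The chosen one uses 8 as it is, with a stable arene that can be used in excess and recovered.

**Alternative 3:** Ring C is cut at C8a–O1, C4a–C4 and O1–C2. Ring A arrives as the symmetric tetramethoxy aryne released from silyl triflate A8; C2, C3, C4 and ring B come from arylpropiolic acid A7. In the forward key step a fluoride source generates the aryne and the carboxylate oxygen of A7 adds to it. The aryl anion then attacks its own ester carbonyl (acyl migration), and the resulting ortho-acylphenoxide adds to the ynone to close the pyranone, giving A6.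
- *For:* the aryne is symmetric, so either terminus gives the same product. Three bonds and ring C form in one operation, and the attachment point of ring B is fixed by the synthesis of A7. On bonds per step and on regiochemical certainty it is stronger than the chosen route.
- *Against:* A8 is a hexasubstituted benzene that would itself be made in several steps from phenol 4, the same intermediate the chosen route uses. Both aryne carbons are flanked by methoxy groups, and protonation of the aryl anion by the acid (giving a simple aryl ester) competes with the four-membered acyl transfer. A7 is an electron-rich propiolic acid prone to decarboxylation. The end game is no shorter, since the benzyl ethers and the 5-methyl ether must still be cleaved.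
- *Comparison:* the chosen route reaches the same oxygenation pattern from 4 in two further steps to 8 and couples it with an unfunctionalized arene.

Key step: step 6

## Route

Remark: 1,2,3,4-tetramethoxybenzene (1) is taken as a purchasable compound; equivalents and temperatures are proposed values.

Step 1
Reactants: 1 1,2,3,4-tetramethoxybenzene
Product: 2 2,3,4,5-tetramethoxybenzaldehyde
Conditions: Cl2CHOMe (1.2 equiv), TiCl4 (2 equiv), CH2Cl2, 0 °C; then ice-water
Reagents that add atoms: dichloromethyl methyl ether, COC(Cl)Cl; water, O
Why: Rieche formylation, an electrophilic aromatic substitution by the TiCl4-activated chloromethyl oxocarbenium ion; the two free positions of 1 are equivalent by symmetry and each is ortho and para to a methoxy group, so a single aldehyde should form, and the formyl group deactivates the ring against a second substitution.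

Step 2
Reactants: 2 2,3,4,5-tetramethoxybenzaldehyde
Product: 4 2,3,4,5-tetramethoxyphenol, via aryl formate 3 (not isolated)
Conditions: mCPBA (1.3 equiv), CH2Cl2, 0 °C to rt; aq NaHCO3 wash; crude 3 in MeOH, K2CO3 (0.3 equiv), rt
Reagents that add atoms: mCPBA, O=C(OO)c1cccc(Cl)c1
Why: Baeyer–Villiger oxidation in its Dakin-type course: in the Criegee adduct the electron-rich aryl group, with ortho and para methoxy groups, migrates in preference to hydride and gives formate 3, which base-catalysed methanolysis cleaves to the phenol under conditions too mild to touch the methyl ethers.

Step 3
Reactants: 4 2,3,4,5-tetramethoxyphenol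
Product: 5 1-(2-hydroxy-3,4,5,6-tetramethoxyphenyl)ethan-1-one
Conditions: BF3·OEt2 (3 equiv), AcOH, 90 °C; then water, aq NaOAc
Reagents that add atoms: acetic acid, CC(=O)O
Why: Friedel–Crafts acetylation of a phenol (direct C-acylation, or O-acylation followed by Fries shift): the only unsubstituted ring carbon of 4 lies ortho to the hydroxyl, so regiochemistry is not in question, and the product is held as its difluoroboron chelate, which is hydrolysed on work-up.

Step 4
Reactants: 5 1-(2-hydroxy-3,4,5,6-tetramethoxyphenyl)ethan-1-one; 6 N,N-dimethylformamide dimethyl acetal
Product: 8 5,6,7,8-tetramethoxy-4H-chromen-4-one, via enaminone 7 (not isolated)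
Conditions: 6 (3 equiv), toluene, 100 °C; evaporate; conc. HCl, CH2Cl2, rt
Reagents that add atoms: none
Why: Enaminone route to chromones: condensation of the acetyl methyl group with amide acetal 6 gives E-enaminone 7 with loss of two molecules of methanol, and acid then promotes 6-endo addition of the phenol oxygen to the β-carbon and elimination of dimethylamine, which closes the pyranone and leaves C2 and C3 unsubstituted.

Step 5
Reactants: 9 resorcinol
Product: 10 1,3-diisopropoxybenzene
Conditions: 2-bromopropane (3 equiv), K2CO3 (3 equiv), DMF, 70 °C
Reagents that add atoms: 2-bromopropane, CC(C)Br
Why: Williamson ether synthesis; carbonate in a dipolar aprotic solvent favours O- over C-alkylation of the resorcinol anion, and the excess of the secondary bromide makes up for its loss by elimination.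

Step 6
Reactants: 8 5,6,7,8-tetramethoxy-4H-chromen-4-one; 10 1,3-diisopropoxybenzene
Product: 11 2-(2,4-diisopropoxyphenyl)-5,6,7,8-tetramethoxy-4H-chromen-4-one
Conditions: Pd(OAc)2 (10 mol %), AgOAc (3 equiv), CsOPiv (1 equiv), PivOH, 10 (10 equiv), 110 °C
Reagents that add atoms: none
Why: This is a Pd(OAc)2-catalysed twofold C–H oxidative cross-coupling of the Fujiwara–Moritani type, the closest known reaction being the C2 arylation of chromones by simple arenes under divalent palladium with a silver carboxylate as terminal oxidant. Pivalate-assisted electrophilic palladation of 10 should give an arylpalladium pivalate at C4 (equivalent to C6), the position ortho to one isopropoxy group and para to the other. This species adds across the C2=C3 bond of 8 in the conjugate sense, aryl to the β-carbon C2 and palladium to C3, where it equilibrates with the oxygen-bound enolate. Return of palladium to C3 on the face syn to the C2 hydrogen allows β-hydride elimination, which restores the C2=C3 bond and gives 11; zerovalent palladium is brought back to divalent palladium by two equivalents of AgOAc. No ring is closed and no stereocentre is formed, since the only sp3 centres are transient. The step needs three selectivities: on the arene C4 over C2 and C5, secured by ortho/para activation and by the two branched ethers that shield C2; on the chromone C2 over C3, secured by the polarity of the enone, which sends the aryl group to the β-carbon; and cross- over homo-coupling, secured by the excess of 10 and by ring A of 8 having no C–H bond. The isopropyl ethers add no aromatic or benzylic C–H bond that could be palladated.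

Step 7
Reactants: 11 2-(2,4-diisopropoxyphenyl)-5,6,7,8-tetramethoxy-4H-chromen-4-one
Product: 12 tamadone, 2-(2,4-dihydroxyphenyl)-5-hydroxy-6,7,8-trimethoxy-4H-chromen-4-one
Conditions: BCl3 (1 M in CH2Cl2, 6 equiv), CH2Cl2, −78 °C to 0 °C; then 1 M HCl, rt
Reagents that add atoms: none
Why: Lewis-acid dealkylation with BCl3: the secondary isopropyl ethers ionize readily from their boron complexes and are lost first, and the 5-methoxy group is then cleaved because boron is held between O5 and the C4 carbonyl in a six-membered chelate that delivers chloride to the methyl group. The methoxy groups at C6, C7 and C8 lack this chelation, and plain aryl methyl ethers react slowly with BCl3 at or below 0 °C; aqueous acid hydrolyses the borates and releases the three phenols of 12.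

## Compound list

1 | 1,2,3,4-tetramethoxybenzene | COc1ccc(OC)c(OC)c1OC | starting material
2 | 2,3,4,5-tetramethoxybenzaldehyde | COc1cc(C=O)c(OC)c(OC)c1OC | intermediate
3 | 2,3,4,5-tetramethoxyphenyl formate | COc1cc(OC=O)c(OC)c(OC)c1OC | intermediate
4 | 2,3,4,5-tetramethoxyphenol | COc1cc(O)c(OC)c(OC)c1OC | intermediate
5 | 1-(2-hydroxy-3,4,5,6-tetramethoxyphenyl)ethan-1-one | CC(=O)c1c(O)c(OC)c(OC)c(OC)c1OC | intermediate
6 | N,N-dimethylformamide dimethyl acetal | COC(OC)N(C)C | starting material
7 | (E)-3-(dimethylamino)-1-(2-hydroxy-3,4,5,6-tetramethoxyphenyl)prop-2-en-1-one | CN(C)/C=C/C(=O)c1c(O)c(OC)c(OC)c(OC)c1OC | intermediate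
8 | 5,6,7,8-tetramethoxy-4H-chromen-4-one | COc1c(OC)c(OC)c2c(=O)ccoc2c1OC | intermediate
9 | resorcinol | Oc1cccc(O)c1 | starting material
10 | 1,3-diisopropoxybenzene | CC(C)Oc1cccc(OC(C)C)c1 | intermediate
11 | 2-(2,4-diisopropoxyphenyl)-5,6,7,8-tetramethoxy-4H-chromen-4-one | COc1c(OC)c(OC)c2c(=O)cc(-c3ccc(OC(C)C)cc3OC(C)C)oc2c1OC | intermediate
12 | tamadone, 2-(2,4-dihydroxyphenyl)-5-hydroxy-6,7,8-trimethoxy-4H-chromen-4-one | COc1c(OC)c(O)c2c(=O)cc(-c3ccc(O)cc3O)oc2c1OC | target

## Step count and least certain steps

Total: 7 steps. Longest linear sequence: 6 steps (steps 1, 2, 3, 4, 6, 7 from 1); step 5 is a one-step branch that joins at step 6.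

**Step 6 (key step).** The ortho isopropoxy group next to the palladated carbon may slow aryl transfer to the chromone. Oxidative homocoupling of 10 and reduction of the catalyst to palladium metal could then outrun the cross-coupling. Palladation could also leak to C5 of the arene, which is the less hindered site under a carboxylate-assisted pathway, or to C3 of the chromone, giving regioisomers and chromone dimers. The fallback gives up C–H coupling for the classical condensation route; it sets out from 5 and 10 and comes back at 11. Vilsmeier–Haack formylation of 10 (POCl3, DMF) should give 2,4-diisopropoxybenzaldehyde F1. Claisen–Schmidt condensation of F1 with acetophenone 5 (KOH, EtOH) should give the chalcone (E)-3-(2,4-diisopropoxyphenyl)-1-(2-hydroxy-3,4,5,6-tetramethoxyphenyl)prop-2-en-1-one F2. Oxidative cyclization of F2 with catalytic I2 in DMSO at about 120 °C closes ring C and dehydrogenates to 11.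

**Step 7.** Dealkylation may overrun: once the boron chelate sits on O5 and the mixture is warmed enough to cleave the 5-methyl ether, the neighbouring 6-methoxy group may also be lost. If the mixture is kept too cold, the 5-methyl ether may survive. (Ring opening and reclosure of the pyranone through O5, a Wessely–Moser shift, would be degenerate here because C6 and C8 both carry methoxy, so it is no concern.) The fallback separates the two events by mechanism; it sets out from 11 and comes back at 12. Aqueous-ethanolic HCl at reflux should hydrolyse only the 5-methoxy group, by addition–elimination at C5 of the carbonyl-protonated vinylogous ester, to give 2-(2,4-diisopropoxyphenyl)-5-hydroxy-6,7,8-trimethoxy-4H-chromen-4-one F3. BCl3 at −78 °C then removes only the two isopropyl ethers from F3 to give 12, with no warming phase that would expose the 6-methoxy group.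

**Step 3.** The acylation may stop at the O-acetate, or the hot Lewis acid may cleave the methoxy group that ends up next to the chelated ketone. Acid-promoted degradation of the very electron-rich phenol is also possible. The fallback moves the acylation to a fully methylated ring; it sets out from 4 and comes back at 5. O-Methylation of 4 (MeI, K2CO3, acetone) should give pentamethoxybenzene F4. Friedel–Crafts acetylation of F4 (AcCl, AlCl3, CH2Cl2, 0 °C) should give 1-(2,3,4,5,6-pentamethoxyphenyl)ethan-1-one F5. Kept with AlCl3 in the same pot, F5 should lose one of its two equivalent ortho methyl groups by chelation-controlled cleavage, so only 5 can form.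

**Step 2.** The peracid may over-oxidize the electron-rich ring; in particular, phenol 4 or its formate could be taken on towards a quinone if oxidant or time is in excess. The fallback avoids the peracid and bypasses steps 1 and 2; it sets out from 1 and comes back at 4. Directed ortho-lithiation of 1 (n-BuLi, TMEDA, THF, 0 °C), quenching with B(OMe)3 and hydrolysis should give (2,3,4,5-tetramethoxyphenyl)boronic acid F6. Oxidation of F6 with H2O2 and NaOH gives 4.

## Further compounds

F1 | step 6 | 2,4-diisopropoxybenzaldehyde | CC(C)Oc1ccc(C=O)c(OC(C)C)c1
F2 | step 6 | (E)-3-(2,4-diisopropoxyphenyl)-1-(2-hydroxy-3,4,5,6-tetramethoxyphenyl)prop-2-en-1-one | COc1c(OC)c(OC)c(C(=O)/C=C/c2ccc(OC(C)C)cc2OC(C)C)c(O)c1OC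
F3 | step 7 | 2-(2,4-diisopropoxyphenyl)-5-hydroxy-6,7,8-trimethoxy-4H-chromen-4-one | COc1c(OC)c(O)c2c(=O)cc(-c3ccc(OC(C)C)cc3OC(C)C)oc2c1OC
F4 | step 3 | pentamethoxybenzene | COc1cc(OC)c(OC)c(OC)c1OC
F5 | step 3 | 1-(2,3,4,5,6-pentamethoxyphenyl)ethan-1-one | CC(=O)c1c(OC)c(OC)c(OC)c(OC)c1OC
F6 | step 2 | (2,3,4,5-tetramethoxyphenyl)boronic acid | COc1cc(B(O)O)c(OC)c(OC)c1OC
A1 | alternative 1 | 2-[2,4-bis(benzyloxy)phenyl]-5-hydroxy-6,7,8-trimethoxy-4H-chromen-4-one | COc1c(OC)c(O)c2c(=O)cc(-c3ccc(OCc4ccccc4)cc3OCc3ccccc3)oc2c1OC
A2 | alternative 1 | 4-{6-[2,4-bis(benzyloxy)phenyl]-4-oxo-4H-pyran-2-yl}-2,3,4-trimethoxycyclobut-2-en-1-one | COC1=C(OC)C(OC)(c2cc(=O)cc(-c3ccc(OCc4ccccc4)cc3OCc3ccccc3)o2)C1=O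
A3 | alternative 2 | 2-(2,4-dihydroxyphenyl)-5,6,7,8-tetramethoxy-4H-chromen-4-one | COc1c(OC)c(OC)c2c(=O)cc(-c3ccc(O)cc3O)oc2c1OC
A4 | alternative 2 | 2-ethynyl-5,6,7,8-tetramethoxy-4H-chromen-4-one | C#Cc1cc(=O)c2c(OC)c(OC)c(OC)c(OC)c2o1
A5 | alternative 2 | 1-methoxy-1,3-bis(trimethylsilyloxy)buta-1,3-diene | COC(O[Si](C)(C)C)=CC(=C)O[Si](C)(C)C
A6 | alternative 3 | 2-[2,4-bis(benzyloxy)phenyl]-5,6,7,8-tetramethoxy-4H-chromen-4-one | COc1c(OC)c(OC)c2c(=O)cc(-c3ccc(OCc4ccccc4)cc3OCc3ccccc3)oc2c1OC
A7 | alternative 3 | 3-[2,4-bis(benzyloxy)phenyl]prop-2-ynoic acid | OC(=O)C#Cc1ccc(OCc2ccccc2)cc1OCc1ccccc1
A8 | alternative 3 | 2,3,4,5-tetramethoxy-6-(trimethylsilyl)phenyl trifluoromethanesulfonate | COc1c(OC)c(OC)c([Si](C)(C)C)c(OS(=O)(=O)C(F)(F)F)c1OC
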